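Conventions: germacrane numbering (C1–C15) is used for the target and for every intermediate, the bicyclic ones included; β is the face of ring A that carries the C3 oxygen. Compounds 1–33 are numbered in the order of the steps.

Assumption: (tributylstannyl)methanol 11 and ethyl 2-(diethoxyphosphoryl)acrylate 25 are taken as purchasable, and the two C5 epimers formed in step 11 are carried together because they converge at ketone 18.

## Analysis of the target

The target is a germacranolide: a cyclodeca-1(10),4-diene (C1–C10) whose C6 oxygen and C7 carbon are tied into an α,β-unsaturated γ-lactone (O–C12(=O)–C11=C7) carrying the free C13 hydroxymethyl group on C11. C1=C10 is Z and bears methyl C14, C4=C5 is E and bears methyl C15, and C3 and C9 carry acetoxy groups. The stereocentres are C3 (S), C6 (R) and C9 (S). C3 and C6 sit at the two ends of the E alkene, C9 is separated from C6 by C7 and C8, and no ring fusion relays one centre to the next, so each needs its own source of control. Sensitive features are the two allylic acetates, the butenolide (C6–H is allylic and γ to the lactone carbonyl; C8–H2 is vinylogously acidic and lies next to the C9 acetate, which can be lost by elimination), and the need to keep one primary alcohol free beside two acylated secondary ones. The main difficulty is the strained ten-membered ring with two trisubstituted alkenes of opposite geometry, which direct cyclisation serves poorly. The strategy rests on one feature: C1=C10 with C9, C2, C3 and C4 fits a cyclohexene (ring A) once a C4–C9 bond is drawn. In that bicycle the C9 oxygen, C4 and C5 are 1,3-related, so the extra bond can later be cut with loss of a leaving group from C5. Ring B (C4–C5–C6–C7–C8–C9) then carries every oxygen the lactone needs.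

## Retrosynthetic reasoning

Target 33 is taken back to butenolide 30 by functional-group changes only. The C13 alcohol stays a 4-methoxybenzyl ether (32) until both acetates are in place, and the acetates come from bis-silyl ether 30 through diol 31. No skeletal bond is cut; the gain is that the base-labile acetates and the free allylic alcohol exist only in the last three steps.

The butenolide of 30 is opened at C7=C11 and at the C6–O–C12 ester bond, giving keto phosphonate 29, its ketal 28, and then alcohol 24 plus acid 27. The cut is made here because C7 becomes a ketone and C6 a carbinol, an α-oxygenated ketone that ring B of a decalin can carry in masked form, and because C11–C13 arrive together in 27. Forward, C6 is acylated while C7 is still a ketal, the ketone is then freed, and an intramolecular Horner–Wadsworth–Emmons reaction closes the five-membered ring.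

The C9 carbinol of 24 (through 23 and 22) is returned to the ketone of dienone 21. C9 has no neighbour that could direct a hydride, so the forward reduction has to be reagent-controlled. The new oxygen is carried as a silyl ether because it later sits β to the C7 ketone, where a poor leaving group is wanted.

Dienone 21 is the key disconnection. Reconnecting C4–C9 and placing a leaving group on C5 gives the trans-fused hydroxy mesylate 20. This removes the medium ring from the problem: the Z alkene is locked in ring A, the E alkene follows from the chair of ring B, and the ten-membered ring appears by cleavage rather than closure. Forward, the C9 alkoxide must fragment with the C5–O bond anti-periplanar to C4–C9.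

Mesylate 20 comes from diol 19, whose C5 carbinol is traced to ketone 18 and this to the epimeric alcohols 17. The detour through the ketone is deliberate: the axial C9 hydroxyl can deliver hydride to C5 from the α face and so sets the equatorial 5β-oxygen whatever the ring closure gave. The C7 ketal is in place before C5 becomes a ketone or a mesylate, so neither a 1,3-diketone nor a β-mesyloxy ketone ever exists.

Ring B of 17 (through ketone 16) is opened at C5–C6, an aldol retron, giving keto aldehyde 15. This bond is chosen because C6 then arrives already carrying its protected oxygen, so C5 and C6 never have to be told apart as free alcohols. The equatorial position of the C6 ether is enforced by the axial C4 methyl. Forward, the ring must close without base, because the tertiary C9 carbinol is a retro-aldol risk.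

The C6–C7 bond of 15 (through 14 and 13) is cut to lactone 10 and stannane 12. The lactone carbonyl is C7, and the alkoxymethyl nucleophile from 12 brings C6 with its oxygen. The forward acylation must stop at the ketone stage.

Lactone 10 is opened at C8–C9 to bromoacetate 9, the ester of alcohol 8. This is where the ring fusion is decided. A free carbon nucleophile should attack the C9 ketone anti to the pseudo-axial C4 methyl, or be blocked by an axial C3 ether in the other half-chair, and would give the cis-fused carbinol. A two-atom tether from the C3 oxygen can only reach the β face, so C8 ends cis to O3 and the C9 hydroxyl trans to the C4 methyl, as trans-decalin 20 requires.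

The quaternary C4 of 8 is cut at C4–C5 and then at C4–C15, back through 6 to hydroxy enone 4. The order matters: the second electrophile enters anti to the C3 oxygen, so the methyl group goes in first and the C5 unit second. C5 is introduced as a protected aldehyde so that it stays inert while C8 and C6 are attached.

Hydroxy enone 4 comes from acetate 3 and this from carvone 1 by excision of the isopropenyl group with retention. The carvone stereocentre becomes C3, the only centre taken from the chiral pool, and the enone of 1 supplies C9, C10, C1 and methyl C14.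

## Alternatives that were turned down

Alternative 1: The disconnection is C6–C7, C11–C12 and C12–O, opening both the ten-membered ring and the butenolide to the acyclic ynal A1 (C6 aldehyde, C7≡C11 alkyne with silylated C13, both acetates in place). The forward key step is a hetero-Pauson–Khand reaction: a low-valent metal (Mo(CO)6 with dimethyl sulfoxide, or Cp2Ti(PMe3)2) joins aldehyde, alkyne and CO to give A2, one desilylation from the target.
- For: it is convergent, uses very few steps after the key step, and fixes both alkene geometries and two stereocentres in an open chain.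
- Against: the oxametallacycle needs aldehyde and alkyne on one metal centre, which is favourable when a five- or six-membered carbocycle forms but carries the full entropic and transannular cost of a ten-membered ring here. C6 is created in that step with only remote centres to control it. Two allylic acetates are exposed to a low-valent metal that can ionise them.
- Comparison: this route is clearly stronger on step economy. The chosen strategy is longer but forms the medium ring by cutting a bond and sets C6 in a rigid chair.

Alternative 2: The disconnection is C5–C6, leaving the seco compound A3, an E-alkenyl iodide at C5 tethered to a 2-silyloxyfuran whose free position is C6. In the forward step zerovalent palladium (Pd2(dba)3, P(t-Bu)3, ZnF2) inserts into the C–I bond and alkenylates the furan at its γ carbon, closing the ring and restoring the butenolide in A4.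
- For: the E geometry is built into the iodide, the butenolide carbons are assembled beforehand, and the end-game is one deprotection.
- Against: the γ-coupling is an intermolecular reaction type; used for ring closure it must form a ten-membered ring containing an E-trisubstituted alkene, with α- against γ-selectivity and the C6 configuration both left to the macrocycle. The C3 and C9 acetates are allylic and are substrates for π-allyl formation by the same catalyst. The product's C6–H is acidic under the fluoride conditions.
- Comparison: it is equal or better on convergence. The chosen strategy has no palladium near allylic esters and has substrate-fixed stereochemistry at C6.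

Alternative 3: The disconnection is C7–C8 through a Claisen retron. The C9 ketone A7 with a 2-propenyl branch at C7 is traced to the macrocyclic allyl vinyl ether A6 and this to the twelve-membered lactone A5. Forward, A5 is methylenated with Cp2TiMe2 and the resulting A6 rearranges on heating, forming C7–C8 and the C9 ketone while the ring contracts from twelve to ten atoms.
- For: a twelve-membered lactone is easier to close than a ten-membered carbocycle, the contraction is well ordered through a cyclic transition state, and it gives the same C9 ketone as the chosen route.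
- Against: A5 still needs a macrolactonisation with both alkenes in the seco acid, and methylenation must be selective in a polyfunctional macrocycle. C7 forms as a mixture. The branch arrives at the wrong oxidation level, so after the key step C12 has to be oxidised, the lactone closed and the exocyclic alkene moved to C7=C11 with C13 oxygenated, a long and uncertain end-game.
- Comparison: the two routes are equal up to the C9 ketone. The chosen strategy delivers C7 as a ketone and C6 as a defined carbinol, which is what the butenolide closure needs.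

Key step: step 16

## Route

Step 1
Reactants: 1 (S)-(+)-carvone
Product: 3 (1S)-4-methyl-5-oxocyclohex-3-en-1-yl acetate, via methoxy hydroperoxide 2 (not isolated)
Conditions: O3, CH2Cl2/MeOH (1:1), −78 °C; then Ac2O, Et3N, DMAP (4-dimethylaminopyridine, cat.), −78 °C to rt
Reagents that add atoms: ozone, O=[O+][O-]; methanol, CO
Why: The electron-rich 1,1-disubstituted alkene should be ozonised in preference to the enone alkene, and methanol traps the carbonyl oxide as 2. Acylation of 2 triggers a Criegee rearrangement in which the ring carbon migrates to oxygen with retention, so the carvone stereocentre becomes the C3 carbinol centre.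

Step 2
Reactants: 3 (1S)-4-methyl-5-oxocyclohex-3-en-1-yl acetate
Product: 4 (5S)-5-hydroxy-2-methylcyclohex-2-en-1-one
Conditions: K2CO3 (0.2 equiv), MeOH, 0 °C
Reagents that add atoms: none
Why: Base-catalysed transesterification; a catalytic amount of carbonate at 0 °C should remove the acetate before the β-acetoxy ketone can eliminate by E1cB.

Step 3
Reactants: 4 (5S)-5-hydroxy-2-methylcyclohex-2-en-1-one
Product: 6 (5S,6R)-5-hydroxy-2,6-dimethylcyclohex-2-en-1-one, via dilithium alkoxide enolate 5 (not isolated)
Conditions: LiN(i-Pr)2 (2.2 equiv), THF, −78 °C; MeI (1.1 equiv), −78 to −40 °C; then H2O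
Reagents that add atoms: iodomethane, CI
Why: Two equivalents of amide base give the alkoxide α'-enolate 5, whose oxide cannot act as a β-leaving group, and C-methylation follows the Fráter–Seebach pattern. The configuration of the new centre does not matter because C4 is enolised again in step 4.

Step 4
Reactants: 6 (5S,6R)-5-hydroxy-2,6-dimethylcyclohex-2-en-1-one
Product: 8 (5S,6S)-6-(dimethoxymethyl)-5-hydroxy-2,6-dimethylcyclohex-2-en-1-one, via bis(trimethylsilyl) dienol ether 7 (not isolated)
Conditions: LiN(i-Pr)2 (2.2 equiv), Me3SiCl (2.5 equiv), THF, −78 °C; then HC(OMe)3, Me3SiOTf (10 mol%), CH2Cl2, −78 °C; aq. citric acid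
Reagents that add atoms: trimethyl orthoformate, COC(OC)OC
Why: The tetrasubstituted enolate is trapped as 7, and the dialkoxycarbenium ion from the orthoformate attacks C4 in a Mukaiyama-type alkylation anti to the adjacent C3 silyloxy group. This sets the quaternary centre with the methyl cis to the C3 oxygen and C5 as a masked aldehyde; the C3 silyl ether is lost on acidic work-up.

Step 5
Reactants: 8 (5S,6S)-6-(dimethoxymethyl)-5-hydroxy-2,6-dimethylcyclohex-2-en-1-one
Product: 9 (1S,2S)-2-(dimethoxymethyl)-2,4-dimethyl-3-oxocyclohex-4-en-1-yl bromoacetate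
Conditions: BrCH2COBr, pyridine, CH2Cl2, −20 °C
Reagents that add atoms: bromoacetyl bromide, BrCC(Br)=O
Why: Acylation of the only hydroxyl; the weak base should not provoke retro-aldol opening of the β-hydroxy ketone.

Step 6
Reactants: 9 (1S,2S)-2-(dimethoxymethyl)-2,4-dimethyl-3-oxocyclohex-4-en-1-yl bromoacetate
Product: 10 bridged hydroxy lactone 9-(dimethoxymethyl)-5-hydroxy-6,9-dimethyl-2-oxabicyclo[3.3.1]non-6-en-3-one (germacrane C9 carbinol; C8 cis to O3; 9α-OH; 4β-CH3)
Conditions: SmI2 (2.5 equiv), THF, −78 °C
Reagents that add atoms: none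
Why: Reduction of the C–Br bond gives a trivalent samarium ester enolate that adds to the C9 ketone through a chelated chair (intramolecular Reformatsky reaction of a β-acyloxy ketone). The two-atom tether from the axial C3 oxygen can only reach the β face, so C8 ends cis to O3 and the C9 hydroxyl trans to the C4 methyl, which a free nucleophile attacking anti to the axial methyl should not give.

Step 7
Reactants: 11 (tributylstannyl)methanol
Product: 12 tributyl{[(4-methoxybenzyl)oxy]methyl}stannane
Conditions: NaH, THF/DMF, 0 °C; 4-MeOC6H4CH2Cl, Bu4NI (cat.), rt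
Reagents that add atoms: 4-methoxybenzyl chloride, COc1ccc(CCl)cc1
Why: Williamson etherification of the primary stannyl carbinol.

Step 8
Reactants: 10 bridged hydroxy lactone; 12 tributyl{[(4-methoxybenzyl)oxy]methyl}stannane
Product: 13 keto diol 1-[6-(dimethoxymethyl)-1,5-dihydroxy-2,6-dimethylcyclohex-2-en-1-yl]-3-[(4-methoxybenzyl)oxy]propan-2-one (3β-OH; 4β-CH3; 9α-OH)
Conditions: 12 (2.6 equiv), n-BuLi (2.5 equiv), THF, −78 °C; then 10, −78 °C; aq. NH4Cl
Reagents that add atoms: none
Why: Tin–lithium exchange gives the α-alkoxymethyllithium; one equivalent is spent on the C9 hydroxyl and the next adds to the lactone carbonyl, stopping at the tetrahedral lithium lactolate at −78 °C. Work-up should give the α-alkoxy ketone (in equilibrium with its bridged lactol), with C6 and its protected oxygen in place.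

Step 9
Reactants: 13 keto diol
Product: 14 C3 tert-butyldimethylsilyl ether of 13 (3β-OTBS; 9α-OH)
Conditions: t-BuMe2SiCl, imidazole, DMF, 0 °C to rt
Reagents that add atoms: tert-butyldimethylsilyl chloride, CC(C)(C)[Si](C)(C)Cl
Why: The secondary C3 hydroxyl of the open form is silylated in preference to the tertiary C9 hydroxyl, which also draws the lactol equilibrium to the open keto form.

Step 10
Reactants: 14 C3 silyl ether
Product: 15 keto aldehyde 6-(tert-butyldimethylsilyloxy)-2-hydroxy-2-{3-[(4-methoxybenzyl)oxy]-2-oxopropyl}-1,3-dimethylcyclohex-3-ene-1-carbaldehyde (3β-OTBS; 4β-CH3; 9α-OH)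
Conditions: LiBF4, MeCN/H2O (50:1), 50 °C
Reagents that add atoms: water, O
Why: Mild Lewis-acid hydrolysis of the dimethyl acetal should leave the secondary silyl ether and the tertiary allylic alcohol untouched; the aldehyde has no α-hydrogen and cannot epimerise.

Step 11
Reactants: 15 keto aldehyde
Product: 16 trans-decalin ketone (ring B closed; 3β-OTBS; 4β-CH3; 5-OSiMe3 as both epimers; 6α-OPMB; 7-oxo; 9α-OSiMe3; 1(10)-ene)
Conditions: Me3SiOTf (3 equiv), i-Pr2NEt (4 equiv), CH2Cl2, −78 to −30 °C; pH 7 buffer
Reagents that add atoms: trimethylsilyl triflate, C[Si](C)(C)OS(=O)(=O)C(F)(F)F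
Why: Soft enolisation silylates the C9 hydroxyl and converts the ketone into its enol silane; only the C6 enol silane can reach the activated C5 aldehyde, so an intramolecular Mukaiyama aldol closes ring B, trans-fused because C5 and C8 are trans on ring A. The C6 ether should take the equatorial position away from the axial C4 methyl, C5 may form as either epimer, and the absence of base should suppress retro-aldol loss of the C9 carbinol.

Step 12
Reactants: 16 trans-decalin ketone
Product: 17 trans-decalin diol ketal (5-OH as both epimers; 7,7-ethylenedioxy; 9α-OH; otherwise as 16)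
Conditions: Me3SiOCH2CH2OSiMe3, Me3SiOTf (10 mol%), CH2Cl2, −78 to −20 °C; then K2CO3, MeOH, rt
Reagents that add atoms: 1,2-bis(trimethylsilyloxy)ethane, C[Si](C)(C)OCCO[Si](C)(C)C
Why: Noyori ketalisation is aprotic and runs with both hydroxyls masked as silyl ethers, which should avoid dehydration of the β-oxygenated ketone. Methanolysis then frees the C5 and C9 hydroxyls when no carbonyl is left for a retro-aldol.

Step 13
Reactants: 17 trans-decalin diol ketal
Product: 18 trans-decalin C5 ketone (5-oxo; 6α-OPMB; 7,7-ethylenedioxy; 9α-OH)
Conditions: Dess–Martin periodinane, NaHCO3, CH2Cl2, rt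
Reagents that add atoms: none
Why: Oxidation of the only secondary alcohol brings both C5 epimers to one ketone; the tertiary C9 hydroxyl and the ketal are inert under buffered conditions.

Step 14
Reactants: 18 trans-decalin C5 ketone
Product: 19 trans-decalin 5β,9α-diol (equatorial 5β-OH)
Conditions: Me4NBH(OAc)3, MeCN/AcOH, −30 °C
Reagents that add atoms: none
Why: Evans–Saksena reduction: the axial C9 hydroxyl binds the acetoxyborohydride and delivers hydride to the α face of C5 (1,3-anti), which should give the equatorial 5β-alcohol.

Step 15
Reactants: 19 trans-decalin 5β,9α-diol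
Product: 20 trans-decalin hydroxy mesylate (3β-OTBS; 4β-CH3; 5β-OMs; 6α-OPMB; 7,7-ethylenedioxy; 9α-OH; 1(10)-ene)
Conditions: MeSO2Cl, Et3N, CH2Cl2, −10 °C
Reagents that add atoms: methanesulfonyl chloride, CS(Cl)(=O)=O
Why: Sulfene mesylation of the secondary C5 hydroxyl; the tertiary C9 hydroxyl does not react and is not deprotonated by the amine, so no fragmentation should start here.

Step 16
Reactants: 20 trans-decalin hydroxy mesylate
Product: 21 (3S,6R,1(10)Z,4E)-3-(tert-butyldimethylsilyloxy)-7,7-ethylenedioxy-6-[(4-methoxybenzyl)oxy]germacra-1(10),4-dien-9-one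
Conditions: KOt-Bu (1.1 equiv), THF, 0 °C; then pH 7 buffer
Reagents that add atoms: none
Why: tert-Butoxide deprotonates the tertiary C9 hydroxyl and the alkoxide lone pair pushes into the C4–C9 σ bond, which breaks while the C4=C5 π bond forms and methanesulfonate leaves C5 in one heterolytic step (Wharton–Grob fragmentation of a 1,3-diol monosulfonate, closest precedent the decalin-to-cyclodecenone version). The ten-membered ring is not closed by bond formation: it is the perimeter of the bicyclo[4.4.0]decene and is uncovered when the shared bond is cut, so the entropic cost of medium-ring closure does not arise. No stereocentre is formed; C4, C5 and C9 become trigonal and C3 and C6 are not touched. The selectivity needed is the E geometry at C4=C5, and the substrate fixes it: in the trans-fused chair the equatorial C5–O bond is anti-periplanar to C4–C9, C6 is anti to C3 and H5 is anti to C15, and this arrangement is carried into the alkene. The Z alkene C1=C10 is the ring A alkene and becomes conjugated with the new C9 ketone. Release of the peri repulsion between the C3 silyl ether and the C5 mesylate adds driving force, and the neopentyl-type C5 centre has no easy substitution or anti-elimination path. The base is consumed as potassium methanesulfonate, so a slight excess at 0 °C should leave little alkoxide to enolise the product towards C8, where E1cB opening of the dioxolane would otherwise threaten.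

Step 17
Reactants: 21 dienone
Product: 22 (3S,6R,9S)-alcohol (9-OH; otherwise as 21)
Conditions: (R)-Me-CBS [(R)-1-methyl-3,3-diphenyltetrahydro-1H,3H-pyrrolo[1,2-c][1,3,2]oxazaborole] (0.5 equiv), catecholborane (1.8 equiv), toluene, −78 °C
Reagents that add atoms: none
Why: Corey–Bakshi–Shibata reduction: the α-methyl alkenyl group should act as the large substituent, so the (R)-catalyst should deliver hydride to the face that gives the 9S allylic alcohol. Catecholborane at low temperature avoids conjugate reduction and hydroboration.

Step 18
Reactants: 22 (9S)-alcohol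
Product: 23 3,9-bis(tert-butyldimethylsilyl) ether
Conditions: t-BuMe2SiOTf, 2,6-lutidine, CH2Cl2, −78 to 0 °C
Reagents that add atoms: tert-butyldimethylsilyl triflate, CC(C)(C)[Si](C)(C)OS(=O)(=O)C(F)(F)F
Why: Silylation of the hindered allylic alcohol with the triflate; a silyl ether is used instead of the final acetate because C9–O later sits β to the C7 ketone and a poor leaving group is wanted there.

Step 19
Reactants: 23 bis-silyl ether
Product: 24 C6 alcohol (6-OH; 7,7-ethylenedioxy; 3,9-bis-OTBS)
Conditions: DDQ, CH2Cl2/pH 7 buffer, 0 °C
Reagents that add atoms: none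
Why: Oxidative cleavage of the 4-methoxybenzyl ether by single-electron transfer; silyl ethers, ketal and diene should survive the buffered conditions.

Step 20
Reactants: 25 ethyl 2-(diethoxyphosphoryl)acrylate
Product: 26 ethyl 2-(diethoxyphosphoryl)-3-[(4-methoxybenzyl)oxy]propanoate
Conditions: 4-MeOC6H4CH2OH (1.5 equiv), NaH (10 mol%), THF, 0 °C
Reagents that add atoms: 4-methoxybenzyl alcohol, COc1ccc(CO)cc1
Why: Base-catalysed oxa-Michael addition to the doubly activated alkene.

Step 21
Reactants: 26 phosphono ester
Product: 27 2-(diethoxyphosphoryl)-3-[(4-methoxybenzyl)oxy]propanoic acid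
Conditions: LiOH, THF/H2O (3:1), 0 °C; then 1 M HCl
Reagents that add atoms: lithium hydroxide, [Li+].[OH-]
Why: Saponification of the carboxylic ester at 0 °C; phosphonate esters should not be cleaved under these conditions.

Step 22
Reactants: 24 C6 alcohol; 27 phosphono acid
Product: 28 C6 phosphono ester (6-O-acyl; 7,7-ethylenedioxy; 3,9-bis-OTBS; epimers at the phosphonate carbon)
Conditions: DCC, DMAP (4-dimethylaminopyridine, 0.1 equiv), CH2Cl2, 0 °C to rt
Reagents that add atoms: none
Why: Steglich esterification acylates the hindered C6 hydroxyl while C7 is still a ketal, so no free α-hydroxy ketone that could undergo a ketol shift is ever formed.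

Step 23
Reactants: 28 C6 phosphono ester
Product: 29 keto phosphonate (7-oxo; otherwise as 28)
Conditions: pyridinium p-toluenesulfonate (0.3 equiv), acetone/H2O (10:1), 50 °C
Reagents that add atoms: water, O
Why: Acid-catalysed hydrolysis of the dioxolane; secondary silyl ethers and the allylic ester should tolerate the buffered acid.

Step 24
Reactants: 29 keto phosphonate
Product: 30 butenolide (3S,6R,9S)-3,9-bis(tert-butyldimethylsilyloxy)-13-[(4-methoxybenzyl)oxy]germacra-1(10),4,7(11)-trien-12,6-olide
Conditions: LiCl, DBU, MeCN, 0 °C to rt
Reagents that add atoms: none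
Why: Intramolecular Horner–Wadsworth–Emmons olefination under Masamune–Roush conditions: the phosphonate is far more acidic than the ketone, the carbanion attacks C7 in a 5-exo sense and loss of phosphate gives the C7=C11 alkene. The mild base should spare the β-silyloxy group at C9 and the C6 centre.

Step 25
Reactants: 30 butenolide
Product: 31 3,9-diol (13-OPMB)
Conditions: HF·pyridine, pyridine, THF, 0 °C to rt
Reagents that add atoms: none
Why: Fluoride cleavage of both secondary silyl ethers under buffered, weakly acidic conditions that should not enolise the butenolide.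

Step 26
Reactants: 31 3,9-diol
Product: 32 3,9-diacetate (13-OPMB)
Conditions: Ac2O, pyridine, DMAP (4-dimethylaminopyridine, cat.), CH2Cl2, 0 °C
Reagents that add atoms: acetic anhydride, CC(=O)OC(C)=O
Why: Acetylation of the two secondary allylic alcohols; C13 is still protected, so no differentiation is needed.

Step 27
Reactants: 32 3,9-diacetate
Product: 33 CNP0328753.1, (3S,6R,9S)-3,9-diacetoxy-13-hydroxygermacra-1(10)Z,4E,7(11)-trien-12,6-olide
Conditions: DDQ, CH2Cl2/pH 7 buffer, 0 °C
Reagents that add atoms: none
Why: Oxidative removal of the last 4-methoxybenzyl ether frees the C13 alcohol; acetates and butenolide should be stable to the oxidant.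

## Compound list

1 | (S)-(+)-carvone, (5S)-2-methyl-5-(prop-1-en-2-yl)cyclohex-2-en-1-one | CC1=CC[C@H](C(C)=C)CC1=O | starting material
2 | methoxy hydroperoxide, (5S)-5-(1-hydroperoxy-1-methoxyethyl)-2-methylcyclohex-2-en-1-one (both epimers at the peroxy carbon) | CC1=CC[C@H](C(C)(OC)OO)CC1=O | intermediate
3 | (1S)-4-methyl-5-oxocyclohex-3-en-1-yl acetate | CC1=CC[C@H](OC(C)=O)CC1=O | intermediate
4 | (5S)-5-hydroxy-2-methylcyclohex-2-en-1-one | CC1=CC[C@H](O)CC1=O | intermediate
5 | dilithium alkoxide enolate of 4 | CC1=CC[C@H](O[Li])C=C1O[Li] | intermediate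
6 | (5S,6R)-5-hydroxy-2,6-dimethylcyclohex-2-en-1-one (trans; any cis epimer is carried along) | CC1=CC[C@H](O)[C@@H](C)C1=O | intermediate
7 | (6S)-1,3-dimethyl-2,6-bis(trimethylsilyloxy)cyclohexa-1,3-diene | CC1=CC[C@H](O[Si](C)(C)C)C(C)=C1O[Si](C)(C)C | intermediate
8 | (5S,6S)-6-(dimethoxymethyl)-5-hydroxy-2,6-dimethylcyclohex-2-en-1-one (hydroxyl cis to the C6 methyl) | CC1=CC[C@H](O)[C@@](C)(C(OC)OC)C1=O | intermediate
9 | (1S,2S)-2-(dimethoxymethyl)-2,4-dimethyl-3-oxocyclohex-4-en-1-yl bromoacetate | CC1=CC[C@H](OC(=O)CBr)[C@@](C)(C(OC)OC)C1=O | intermediate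
10 | bridged hydroxy lactone, 9-(dimethoxymethyl)-5-hydroxy-6,9-dimethyl-2-oxabicyclo[3.3.1]non-6-en-3-one (C8 cis to O3 on ring A; 9α-OH; 4β-CH3) | CC1=CC[C@@H]2OC(=O)C[C@@]1(O)[C@]2(C)C(OC)OC | intermediate
11 | (tributylstannyl)methanol | CCCC[Sn](CCCC)(CCCC)CO | starting material
12 | tributyl{[(4-methoxybenzyl)oxy]methyl}stannane | CCCC[Sn](CCCC)(CCCC)COCc1ccc(OC)cc1 | intermediate
13 | keto diol, 1-[6-(dimethoxymethyl)-1,5-dihydroxy-2,6-dimethylcyclohex-2-en-1-yl]-3-[(4-methoxybenzyl)oxy]propan-2-one (3β-OH; 4β-CH3; 9α-OH; in equilibrium with its bridged lactol) | CC1=CC[C@H](O)[C@@](C)(C(OC)OC)[C@]1(O)CC(=O)COCc1ccc(OC)cc1 | intermediate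
14 | C3 tert-butyldimethylsilyl ether of 13 | CC1=CC[C@H](O[Si](C)(C)C(C)(C)C)[C@@](C)(C(OC)OC)[C@]1(O)CC(=O)COCc1ccc(OC)cc1 | intermediate
15 | keto aldehyde, 6-(tert-butyldimethylsilyloxy)-2-hydroxy-2-{3-[(4-methoxybenzyl)oxy]-2-oxopropyl}-1,3-dimethylcyclohex-3-ene-1-carbaldehyde (3β-OTBS; 4β-CH3; 9α-OH) | CC1=CC[C@H](O[Si](C)(C)C(C)(C)C)[C@@](C)(C=O)[C@]1(O)CC(=O)COCc1ccc(OC)cc1 | intermediate
16 | trans-decalin ketone with the C4–C9 bond (3β-OTBS; 4β-CH3; 5-OSiMe3, both epimers; 6α-OPMB; 7-oxo; 9α-OSiMe3; 1(10)-ene) | C[Si](C)(C)O[C@@]12C(C)=CC[C@H](O[Si](C)(C)C(C)(C)C)[C@@]1(C)C(O[Si](C)(C)C)[C@@H](OCc3ccc(OC)cc3)C(=O)C2 | intermediate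
17 | trans-decalin diol ketal (5-OH, both epimers; 7,7-ethylenedioxy; 9α-OH) | O[C@@]12C(C)=CC[C@H](O[Si](C)(C)C(C)(C)C)[C@@]1(C)C(O)[C@@H](OCc3ccc(OC)cc3)C4(OCCO4)C2 | intermediate
18 | trans-decalin C5 ketone (5-oxo; 6α-OPMB; 7,7-ethylenedioxy; 9α-OH) | O[C@@]12C(C)=CC[C@H](O[Si](C)(C)C(C)(C)C)[C@@]1(C)C(=O)[C@@H](OCc3ccc(OC)cc3)C4(OCCO4)C2 | intermediate
19 | trans-decalin 5β,9α-diol | O[C@@]12C(C)=CC[C@H](O[Si](C)(C)C(C)(C)C)[C@@]1(C)[C@H](O)[C@@H](OCc3ccc(OC)cc3)C4(OCCO4)C2 | intermediate
20 | trans-decalin hydroxy mesylate (3β-OTBS; 4β-CH3; 5β-OMs; 6α-OPMB; 7,7-ethylenedioxy; 9α-OH) | O[C@@]12C(C)=CC[C@H](O[Si](C)(C)C(C)(C)C)[C@@]1(C)[C@H](OS(C)(=O)=O)[C@@H](OCc3ccc(OC)cc3)C4(OCCO4)C2 | intermediate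
21 | (3S,6R,1(10)Z,4E)-3-(tert-butyldimethylsilyloxy)-7,7-ethylenedioxy-6-[(4-methoxybenzyl)oxy]germacra-1(10),4-dien-9-one | O=C1CC2(OCCO2)[C@H](OCc3ccc(OC)cc3)/C=C(\C)[C@@H](O[Si](C)(C)C(C)(C)C)C/C=C\1C | intermediate
22 | (3S,6R,9S)-9-alcohol of 21 | O[C@H]1CC2(OCCO2)[C@H](OCc3ccc(OC)cc3)/C=C(\C)[C@@H](O[Si](C)(C)C(C)(C)C)C/C=C\1C | intermediate
23 | 3,9-bis(tert-butyldimethylsilyl) ether (6-OPMB; 7,7-ethylenedioxy) | CC(C)(C)[Si](C)(C)O[C@H]1CC2(OCCO2)[C@H](OCc3ccc(OC)cc3)/C=C(\C)[C@@H](O[Si](C)(C)C(C)(C)C)C/C=C\1C | intermediate
24 | C6 alcohol (6-OH; 7,7-ethylenedioxy; 3,9-bis-OTBS) | CC(C)(C)[Si](C)(C)O[C@H]1CC2(OCCO2)[C@H](O)/C=C(\C)[C@@H](O[Si](C)(C)C(C)(C)C)C/C=C\1C | intermediate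
25 | ethyl 2-(diethoxyphosphoryl)acrylate | C=C(C(=O)OCC)P(=O)(OCC)OCC | starting material
26 | ethyl 2-(diethoxyphosphoryl)-3-[(4-methoxybenzyl)oxy]propanoate (racemic) | CCOC(=O)C(COCc1ccc(OC)cc1)P(=O)(OCC)OCC | intermediate
27 | 2-(diethoxyphosphoryl)-3-[(4-methoxybenzyl)oxy]propanoic acid (racemic) | OC(=O)C(COCc1ccc(OC)cc1)P(=O)(OCC)OCC | intermediate
28 | C6 phosphono ester of 24 (7,7-ethylenedioxy; epimers at the phosphonate carbon) | CC(C)(C)[Si](C)(C)O[C@H]1CC2(OCCO2)[C@H](OC(=O)C(COCc3ccc(OC)cc3)P(=O)(OCC)OCC)/C=C(\C)[C@@H](O[Si](C)(C)C(C)(C)C)C/C=C\1C | intermediate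
29 | keto phosphonate (7-oxo) | CC(C)(C)[Si](C)(C)O[C@H]1CC(=O)[C@H](OC(=O)C(COCc2ccc(OC)cc2)P(=O)(OCC)OCC)/C=C(\C)[C@@H](O[Si](C)(C)C(C)(C)C)C/C=C\1C | intermediate
30 | (3S,6R,9S)-3,9-bis(tert-butyldimethylsilyloxy)-13-[(4-methoxybenzyl)oxy]germacra-1(10)Z,4E,7(11)-trien-12,6-olide | CC(C)(C)[Si](C)(C)O[C@H]1CC2=C(COCc3ccc(OC)cc3)C(=O)O[C@@H]2/C=C(\C)[C@@H](O[Si](C)(C)C(C)(C)C)C/C=C\1C | intermediate
31 | (3S,6R,9S)-3,9-dihydroxy-13-[(4-methoxybenzyl)oxy]germacra-1(10)Z,4E,7(11)-trien-12,6-olide | O[C@H]1CC2=C(COCc3ccc(OC)cc3)C(=O)O[C@@H]2/C=C(\C)[C@@H](O)C/C=C\1C | intermediate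
32 | (3S,6R,9S)-3,9-diacetoxy-13-[(4-methoxybenzyl)oxy]germacra-1(10)Z,4E,7(11)-trien-12,6-olide | CC(=O)O[C@H]1CC2=C(COCc3ccc(OC)cc3)C(=O)O[C@@H]2/C=C(\C)[C@@H](OC(C)=O)C/C=C\1C | intermediate
33 | CNP0328753.1, (3S,6R,9S)-3,9-diacetoxy-13-hydroxygermacra-1(10)Z,4E,7(11)-trien-12,6-olide | CC(=O)O[C@H]1CC2=C(CO)C(=O)O[C@@H]2/C=C(\C)[C@@H](OC(C)=O)C/C=C\1C | target

## Step count and least certain steps

Total step count: 27 (24 in the main line, 1 for stannane 12, 2 for acid 27). Longest linear sequence: 24 steps from 1 to 33 (steps 1–6, 8–19 and 22–27).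

Step 16 (key step). Most likely failure: once the C9 ketone exists, residual alkoxide enolises it towards C8, and from that enolate the C7 dioxolane opens by E1cB elimination or the C1=C10 alkene moves out of conjugation. The product is a β-keto ketal formed in the presence of the base that made it. Fallback: starting from 20, the C9 hydroxyl is silylated (Me3SiOTf, 2,6-lutidine) to the C9 trimethylsilyl ether F1, and the alkoxide is released with anhydrous fluoride (CsF, 18-crown-6, MeCN). The fragmentation then runs as a desilylative Grob fragmentation with no alkoxide base in the flask, and the route is rejoined at 21.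

Step 6. Most likely failure: single-electron reduction of the cross-conjugated enone by SmI2 (ketyl formation, pinacol coupling) or conjugate addition of the metal enolate to C1 competing with addition to the hindered C9 carbonyl. Fallback: starting from 8, the hydroxyl is acetylated (Ac2O, pyridine) to the acetate F2, whose lithium enolate (LiN(SiMe3)2, THF, −78 °C) is cyclised in an intramolecular acetate aldol. This closed-shell route needs no reductant and returns to the main line at 10.

Step 11. Most likely failure: enol silane formation on the C8 side without ring closure, loss of silanol from C5 after closure (β-elimination to the enone), or Lewis-acid-induced retro-aldol cleavage at C9. The neopentyl aldehyde is slow to react and the ketone carries two β-oxygen functions. Fallback: starting from 15, the ring is closed by enamine catalysis (pyrrolidine, AcOH, THF, rt; a Hajos–Parrish-type aldolisation) to the free dihydroxy ketone F3. F3 is ketalised as in step 12 and the route is rejoined at 17.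

Step 17. Most likely failure: poor facial selectivity, because the C8 methylene next to the spiro ketal competes with the alkenyl group for the role of the large substituent and the ten-membered ring has its own conformational bias. Fallback: starting from 21, a substrate-controlled Luche reduction (NaBH4, CeCl3·7H2O, MeOH, −78 °C) is used. If it gives the 9R alcohol F4, this is inverted by a Mitsunobu reaction (4-nitrobenzoic acid, PPh3, diisopropyl azodicarboxylate) to the 9S 4-nitrobenzoate F5, and methanolysis (K2CO3, MeOH) returns to the route at 22.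

Step 24. Most likely failure: loss of 4-methoxybenzyl oxide from the phosphonate anion (retro-oxa-Michael) before it reaches the hindered C7 ketone, or β-elimination of the C9 silyloxy group from the C8 enolate. Fallback: 25 is saponified to 2-(diethoxyphosphoryl)acrylic acid F6. Alcohol 24 is esterified with F6 (DCC) to the C6 phosphonoacrylate F7, and the ketal is hydrolysed to the keto acrylate F8. Treating F8 with 4-methoxybenzyl alcohol and NaH generates the same carbanion by oxa-Michael addition in the presence of excess alkoxide and lets it close by Horner–Wadsworth–Emmons reaction. This tandem sequence returns to the route at 30.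

## Further compounds

F1 | step 16 | C9 trimethylsilyl ether of 20 (3β-OTBS; 5β-OMs; 6α-OPMB; 7,7-ethylenedioxy; 9α-OSiMe3) | C[Si](C)(C)O[C@@]12C(C)=CC[C@H](O[Si](C)(C)C(C)(C)C)[C@@]1(C)[C@H](OS(C)(=O)=O)[C@@H](OCc3ccc(OC)cc3)C4(OCCO4)C2
F2 | step 6 | (1S,2S)-2-(dimethoxymethyl)-2,4-dimethyl-3-oxocyclohex-4-en-1-yl acetate | CC1=CC[C@H](OC(C)=O)[C@@](C)(C(OC)OC)C1=O
F3 | step 11 | trans-decalin dihydroxy ketone (5-OH, both epimers; 6α-OPMB; 7-oxo; 9α-OH; 3β-OTBS) | O[C@@]12C(C)=CC[C@H](O[Si](C)(C)C(C)(C)C)[C@@]1(C)C(O)[C@@H](OCc3ccc(OC)cc3)C(=O)C2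
F4 | step 17 | (3S,6R,9R)-9-alcohol, C9 epimer of 22 | O[C@@H]1CC2(OCCO2)[C@H](OCc3ccc(OC)cc3)/C=C(\C)[C@@H](O[Si](C)(C)C(C)(C)C)C/C=C\1C
F5 | step 17 | (3S,6R,9S)-9-(4-nitrobenzoate) of 22 | O=C(O[C@H]1CC2(OCCO2)[C@H](OCc3ccc(OC)cc3)/C=C(\C)[C@@H](O[Si](C)(C)C(C)(C)C)C/C=C\1C)c1ccc(cc1)[N+](=O)[O-]
F6 | step 24 | 2-(diethoxyphosphoryl)acrylic acid | C=C(C(=O)O)P(=O)(OCC)OCC
F7 | step 24 | C6 2-(diethoxyphosphoryl)acrylate of 24 (7,7-ethylenedioxy) | CC(C)(C)[Si](C)(C)O[C@H]1CC2(OCCO2)[C@H](OC(=O)C(=C)P(=O)(OCC)OCC)/C=C(\C)[C@@H](O[Si](C)(C)C(C)(C)C)C/C=C\1C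
F8 | step 24 | keto acrylate (7-oxo analogue of F7) | CC(C)(C)[Si](C)(C)O[C@H]1CC(=O)[C@H](OC(=O)C(=C)P(=O)(OCC)OCC)/C=C(\C)[C@@H](O[Si](C)(C)C(C)(C)C)C/C=C\1C
A1 | alternative 1 | seco ynal, (2E,4S,6Z,8S)-4,8-diacetoxy-12-(tert-butyldimethylsilyloxy)-3,7-dimethyldodeca-2,6-dien-10-ynal | O=C/C=C(\C)[C@@H](OC(C)=O)C/C=C(/C)[C@@H](OC(C)=O)CC#CCO[Si](C)(C)C(C)(C)C
A2 | alternative 1 | target as its C13 tert-butyldimethylsilyl ether | CC(=O)O[C@H]1CC2=C(CO[Si](C)(C)C(C)(C)C)C(=O)O[C@@H]2/C=C(\C)[C@@H](OC(C)=O)C/C=C\1C
A3 | alternative 2 | seco E-alkenyl iodide with 2-(triisopropylsilyloxy)furan terminus (free furan carbon = C6; C13 as tert-butyldiphenylsilyl ether) | I/C=C(\C)[C@@H](OC(C)=O)C/C=C(/C)[C@@H](OC(C)=O)Cc1coc(O[Si](C(C)C)(C(C)C)C(C)C)c1CO[Si](c1ccccc1)(c1ccccc1)C(C)(C)C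
A4 | alternative 2 | target as its C13 tert-butyldiphenylsilyl ether | CC(=O)O[C@H]1CC2=C(CO[Si](c3ccccc3)(c4ccccc4)C(C)(C)C)C(=O)O[C@@H]2/C=C(\C)[C@@H](OC(C)=O)C/C=C\1C
A5 | alternative 3 | twelve-membered lactone (C9 carbonyl, ring oxygen on the allylic methylene of the C11=C7 alkene) | O=C1OCC(CO[Si](c2ccccc2)(c2ccccc2)C(C)(C)C)=C[C@H](OCc2ccc(OC)cc2)/C=C(\C)[C@@H](O[Si](C)(C)C(C)(C)C)C/C=C\1C
A6 | alternative 3 | macrocyclic allyl vinyl ether from methylenation of A5 | C=C1OCC(CO[Si](c2ccccc2)(c2ccccc2)C(C)(C)C)=C[C@H](OCc2ccc(OC)cc2)/C=C(\C)[C@@H](O[Si](C)(C)C(C)(C)C)C/C=C\1C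
A7 | alternative 3 | ten-membered C9 ketone with C7 2-propenyl side chain (C7 epimers) | O=C1CC(C(=C)CO[Si](c2ccccc2)(c2ccccc2)C(C)(C)C)[C@H](OCc2ccc(OC)cc2)/C=C(\C)[C@@H](O[Si](C)(C)C(C)(C)C)C/C=C\1C
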